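**Retrosynthetic overview**
1. The strategy rests on C3 of the non-brominated indole ring, which is bonded to C2 of the imidazole. That carbon is read as the carbonyl carbon of a 2-aroylimidazole and the neighbouring indole C2–H as the carbon of an N-formyl group on the ortho nitrogen, so the pyrrole ring of this indole is cut across C2–C3 (reductive carbonyl–carbonyl coupling).
2. The keto-formamide is traced back through the ortho-amino and ortho-nitro ketones to a C2-aroylation of bis-SEM 4-(6-bromoindol-3-yl)imidazole with 2-nitrobenzoyl chloride.
3. The imidazole ring is cut to formamide and the 3-chloroacetyl derivative of 6-bromoindole (Friedel–Crafts acylation at indole C3).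
4. Ring order: the brominated indole is bought, the imidazole is formed second, the pyrrole ring of the second indole last; both SEM groups are then removed together.

Key step: step 7

Assumption: SEM = 2-(trimethylsilyl)ethoxymethyl (CH2OCH2CH2SiMe3). The target has no stereocentre, and since its two imidazole N–H tautomers are one compound, SEM on either imidazole nitrogen leads to the same product; the 1,4-isomer is drawn and carried.

Step 1
Reactants: 1 6-bromo-1H-indole; 2 chloroacetyl chloride
Product: 3 1-(6-bromo-1H-indol-3-yl)-2-chloroethan-1-one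
Conditions: Et2AlCl (1.5 equiv), CH2Cl2, 0 °C; then 2 (1.3 equiv), 0 °C → rt; 1 M HCl quench
Reagents that add atoms: none
Why: Et2AlCl-mediated Friedel–Crafts acylation of an N-unprotected indole, in which the aluminium reagent activates the acid chloride and consumes the HCl as ethane, should acylate the most nucleophilic carbon, C3, without N-protection or acid-induced oligomerisation and leave the C6 bromide untouched.

Step 2
Reactants: 3 1-(6-bromo-1H-indol-3-yl)-2-chloroethan-1-one; 4 formamide
Product: 5 6-bromo-3-(1H-imidazol-4-yl)-1H-indole
Conditions: HCONH2 (neat, about 30 equiv), 170 °C; then H2O, aq. NH3 to pH 9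
Reagents that add atoms: formamide (second molecule), NC=O
Why: Bredereck imidazole synthesis from an α-haloketone, in which three molecules of formamide are consumed: one displaces the α-chloride and supplies N1–C2(H), a second supplies N3 by condensation at the ketone carbon before cyclodehydration, and a third is hydrolysed by the water released and binds the HCl as ammonium chloride, which should give the 4-substituted imidazole with the aryl bromide and the indole N–H inert in the neutral melt.

Step 3
Reactants: 5 6-bromo-3-(1H-imidazol-4-yl)-1H-indole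
Product: 6 6-bromo-1-SEM-3-(1-SEM-imidazol-4-yl)indole
Conditions: NaH (2.4 equiv), DMF, 0 °C; SEMCl (2.3 equiv), 0 °C → rt
Reagents that add atoms: 2-(trimethylsilyl)ethoxymethyl chloride (SEMCl), C[Si](C)(C)CCOCCl
Why: Double SN2 N-alkylation of the indolide and imidazolide anions, in which the imidazole should take SEM mainly at the nitrogen remote from the indolyl substituent for steric reasons, and either regioisomer would converge on the same target after deprotection.

Step 4
Reactants: 6 6-bromo-1-SEM-3-(1-SEM-imidazol-4-yl)indole; 7 2-nitrobenzoyl chloride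
Product: 9 [4-(6-bromo-1-SEM-indol-3-yl)-1-SEM-imidazol-2-yl](2-nitrophenyl)methanone, via N-acylimidazolium chloride 8 (not isolated)
Conditions: 7 (2 equiv), Et3N (3 equiv), MeCN, 0 → 50 °C; aqueous work-up
Reagents that add atoms: none
Why: Regel-type C2 aroylation of a 1-alkylimidazole, in which acylation of the free N3 gives 8, Et3N removes its acidified C2–H to an ylide (N-heterocyclic carbene) and the aroyl group ends on C2 with N3 set free again, a path open only to the imidazole ring, so the SEM-indole, the aryl bromide and the nitro group should be spectators.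

Step 5
Reactants: 9 [4-(6-bromo-1-SEM-indol-3-yl)-1-SEM-imidazol-2-yl](2-nitrophenyl)methanone
Product: 10 (2-aminophenyl)[4-(6-bromo-1-SEM-indol-3-yl)-1-SEM-imidazol-2-yl]methanone
Conditions: Fe powder (6 equiv), NH4Cl (5 equiv), EtOH/H2O 4:1, 75 °C; filtration through Celite
Reagents that add atoms: none
Why: Béchamp-type iron reduction under nearly neutral conditions is chemoselective for the nitro group, so the diaryl ketone, the aryl bromide and the acid-sensitive SEM aminals should be kept.

Step 6
Reactants: 10 (2-aminophenyl)[4-(6-bromo-1-SEM-indol-3-yl)-1-SEM-imidazol-2-yl]methanone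
Product: 11 N-[2-({4-(6-bromo-1-SEM-indol-3-yl)-1-SEM-imidazol-2-yl}carbonyl)phenyl]formamide
Conditions: HCO2H/Ac2O premixed (55 °C, 2 h, gives AcOCHO); then 10, THF, 0 °C → rt
Reagents that add atoms: acetic formic anhydride, CC(=O)OC=O (made beforehand from formic acid, OC=O, and acetic anhydride, CC(=O)OC(C)=O)
Why: N-formylation with the mixed anhydride, whose formyl carbonyl is by far the more electrophilic, should acylate even this ketone-deactivated, hydrogen-bonded aniline at or below room temperature, and the weakly acidic medium should leave N-SEM untouched.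

Step 7
Reactants: 11 N-[2-({4-(6-bromo-1-SEM-indol-3-yl)-1-SEM-imidazol-2-yl}carbonyl)phenyl]formamide
Product: 13 6-bromo-1-SEM-3-[2-(1H-indol-3-yl)-1-SEM-imidazol-4-yl]indole, via cyclic titanium 2,3-diolate 12 (not isolated)
Conditions: TiCl3 (4 equiv), Zn dust (8 equiv), DME, reflux, 0.02 M in 11, Ar; filtration through SiO2
Reagents that add atoms: none
Why: Low-valent titanium formed in the flask from TiCl3 and Zn transfers two electrons to the 2-aroylimidazole carbonyl, the most easily reduced group present, and the titanium-bound carbon nucleophile at the future C3 adds to the neighbouring formamide carbonyl to give diolate 12, which a second low-valent titanium centre deoxygenates to the C2=C3 double bond. This is the reductive oxo-amide coupling known as the Fürstner indole synthesis, an intramolecular McMurry-type reaction whose substrate class is the N-acyl 2-aminoaryl ketones, the formyl group here supplying the C2–H of the indole. The pyrrole ring closes in a 5-exo-trig mode, the formamide C=O lying outside the ring being formed. No stereocentre remains, because the two carbinol centres of 12 become planar on deoxygenation. The step needs ketone–amide coupling to win over intermolecular pinacol dimerisation, over-reduction of the ketone and C–Br reduction: the ortho placement of both carbonyls on one benzene ring should make cyclisation fast at this dilution, an amide is not reduced on its own so only the ketone is activated, and aryl bromides and N-SEM aminals are not expected to react with this reagent (excess reagent allows for binding of titanium to the basic imidazole N3).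

Step 8
Reactants: 13 6-bromo-1-SEM-3-[2-(1H-indol-3-yl)-1-SEM-imidazol-4-yl]indole
Product: 14 nortopsentin C
Conditions: Bu4NF (1 M in THF, 8 equiv), H2NCH2CH2NH2 (6 equiv), DMF, 80 °C; then H2O
Reagents that add atoms: none
Why: Fluoride-induced SEM cleavage, in which fluoride attacks silicon and β-elimination releases ethene and formaldehyde from each N–CH2O unit, should free both N–H groups while ethylenediamine traps the formaldehyde before it can hydroxymethylate or bridge the indoles, and the aryl bromide is inert to fluoride.

**Compound list**
1 | 6-bromo-1H-indole | Brc1ccc2cc[nH]c2c1 | starting material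
2 | chloroacetyl chloride | ClCC(Cl)=O | starting material
3 | 1-(6-bromo-1H-indol-3-yl)-2-chloroethan-1-one | O=C(CCl)c1c[nH]c2cc(Br)ccc12 | intermediate
4 | formamide | NC=O | starting material
5 | 6-bromo-3-(1H-imidazol-4-yl)-1H-indole | Brc1ccc2c(-c3c[nH]cn3)c[nH]c2c1 | intermediate
6 | 6-bromo-1-{[2-(trimethylsilyl)ethoxy]methyl}-3-(1-{[2-(trimethylsilyl)ethoxy]methyl}-1H-imidazol-4-yl)-1H-indole (bis-SEM compound) | Brc1ccc2c(-c3cn(COCC[Si](C)(C)C)cn3)cn(COCC[Si](C)(C)C)c2c1 | intermediate
7 | 2-nitrobenzoyl chloride | O=C(Cl)c1ccccc1[N+](=O)[O-] | starting material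
8 | 4-(6-bromo-1-SEM-indol-3-yl)-3-(2-nitrobenzoyl)-1-SEM-imidazol-3-ium chloride | [O-][N+](=O)c1ccccc1C(=O)[n+]1cn(COCC[Si](C)(C)C)cc1-c1cn(COCC[Si](C)(C)C)c2cc(Br)ccc12.[Cl-] | intermediate
9 | [4-(6-bromo-1-SEM-indol-3-yl)-1-SEM-imidazol-2-yl](2-nitrophenyl)methanone | O=C(c1ccccc1[N+](=O)[O-])c1nc(cn1COCC[Si](C)(C)C)-c1cn(COCC[Si](C)(C)C)c2cc(Br)ccc12 | intermediate
10 | (2-aminophenyl)[4-(6-bromo-1-SEM-indol-3-yl)-1-SEM-imidazol-2-yl]methanone | Nc1ccccc1C(=O)c1nc(cn1COCC[Si](C)(C)C)-c1cn(COCC[Si](C)(C)C)c2cc(Br)ccc12 | intermediate
11 | N-[2-({4-(6-bromo-1-SEM-indol-3-yl)-1-SEM-imidazol-2-yl}carbonyl)phenyl]formamide | O=CNc1ccccc1C(=O)c1nc(cn1COCC[Si](C)(C)C)-c1cn(COCC[Si](C)(C)C)c2cc(Br)ccc12 | intermediate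
12 | cyclic dichlorotitanium 2,3-diolate of 3-[4-(6-bromo-1-SEM-indol-3-yl)-1-SEM-imidazol-2-yl]indoline-2,3-diol (tetravalent titanium; idealised monomer; cis by ring constraint; racemic, one enantiomer drawn) | Cl[Ti]1(Cl)O[C@H]2Nc3ccccc3[C@]2(O1)c1nc(cn1COCC[Si](C)(C)C)-c1cn(COCC[Si](C)(C)C)c2cc(Br)ccc12 | intermediate
13 | 6-bromo-1-SEM-3-[2-(1H-indol-3-yl)-1-SEM-imidazol-4-yl]indole | c1ccc2c(c1)[nH]cc2-c1nc(cn1COCC[Si](C)(C)C)-c1cn(COCC[Si](C)(C)C)c2cc(Br)ccc12 | intermediate
14 | nortopsentin C, 6-bromo-3-[2-(1H-indol-3-yl)-1H-imidazol-4-yl]-1H-indole | Brc1ccc2c(-c3c[nH]c(-c4c[nH]c5ccccc45)n3)c[nH]c2c1 | target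

**Step count and risks**
Total steps: 8. Longest linear sequence: 8 steps (from 1).

The three steps most likely to fail:

Step 7 (key step). The titanium-bound ketyl may dimerise intermolecularly or be reduced further to the carbinol or methylene before it attacks the formamide. The basic imidazole nitrogen may also tie up the titanium reagent, and the Lewis-acidic zinc and titanium chlorides may strip SEM at reflux. Fallback, setting out from 9 and returning at 13: the indole is closed at N1–C2 instead. Wittig methylenation of ketone 9 (Ph3PCH3Br, KOt-Bu, THF, 0 °C → rt) should give the 1,1-diarylethene 4-(6-bromo-1-SEM-indol-3-yl)-2-[1-(2-nitrophenyl)ethenyl]-1-SEM-imidazole F1. Cadogan–Sundberg reductive cyclisation of F1 (PPh3, o-dichlorobenzene, 180 °C) should then deoxygenate the nitro group and insert the nitrogen into the terminal vinylic C–H, which gives 13 directly without reducing conditions that could touch the C–Br bond.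

Step 4. N3 acylation may be slowed by the neighbouring indolyl group, chloride may remove SEM from the N-acylimidazolium, and acyl transfer to C2 may stall. Fallback, setting out from 6 and returning at 9: deprotonation at imidazole C2 with TMPMgCl·LiCl (TMP = 2,2,6,6-tetramethylpiperidin-1-yl; THF, −20 °C), an amide base that does not exchange the aryl bromide, should give [4-(6-bromo-1-SEM-indol-3-yl)-1-SEM-imidazol-2-yl]magnesium chloride F2. Addition of F2 to 2-nitrobenzaldehyde at −78 °C, where carbonyl addition should outrun attack on the nitro group, followed by NH4Cl work-up should give the racemic carbinol [4-(6-bromo-1-SEM-indol-3-yl)-1-SEM-imidazol-2-yl](2-nitrophenyl)methanol F3. Oxidation of this doubly activated carbinol with MnO2 in CH2Cl2 at rt should give 9.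

Step 2. Oxazole formation may compete with imidazole formation, and the chloroketone may decompose or tar in formamide at 170 °C. Fallback, setting out from 3 and returning at 5: the nitrogen atoms are introduced stepwise at low temperature. Azide displacement (NaN3, DMF, rt) should give 2-azido-1-(6-bromo-1H-indol-3-yl)ethan-1-one F4. Staudinger reduction (PPh3, THF, then aq. HCl), which keeps the aryl bromide and releases the amine only as its salt so that self-condensation is avoided, should give 2-amino-1-(6-bromo-1H-indol-3-yl)ethan-1-one hydrochloride F5. Condensation of F5 with an excess of formamidine acetate (EtOH, reflux; amidine/α-aminoketone imidazole synthesis) should give 5.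

Further compounds
F1 | step 7 | 4-(6-bromo-1-SEM-indol-3-yl)-2-[1-(2-nitrophenyl)ethenyl]-1-SEM-imidazole | C=C(c1ccccc1[N+](=O)[O-])c1nc(cn1COCC[Si](C)(C)C)-c1cn(COCC[Si](C)(C)C)c2cc(Br)ccc12
F2 | step 4 | [4-(6-bromo-1-SEM-indol-3-yl)-1-SEM-imidazol-2-yl]magnesium chloride | Cl[Mg]c1nc(cn1COCC[Si](C)(C)C)-c1cn(COCC[Si](C)(C)C)c2cc(Br)ccc12
F3 | step 4 | [4-(6-bromo-1-SEM-indol-3-yl)-1-SEM-imidazol-2-yl](2-nitrophenyl)methanol (racemic) | OC(c1ccccc1[N+](=O)[O-])c1nc(cn1COCC[Si](C)(C)C)-c1cn(COCC[Si](C)(C)C)c2cc(Br)ccc12
F4 | step 2 | 2-azido-1-(6-bromo-1H-indol-3-yl)ethan-1-one | [N-]=[N+]=NCC(=O)c1c[nH]c2cc(Br)ccc12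
F5 | step 2 | 2-amino-1-(6-bromo-1H-indol-3-yl)ethan-1-one hydrochloride | Cl.NCC(=O)c1c[nH]c2cc(Br)ccc12
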